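**Retrosynthetic overview**

1. Target 24 ⇐ ether/carbonate cleavage of benzylidene-indane 23 ⇐ one-electron oxidative opening of head-to-head tetraarylcyclobutane 22 (anisyl–aryl bond broken, ring B closes the indane, proton loss gives the benzylidene).
2. Feature used: indane C1–C2 joins the two stilbene carbons that carry resorcinol rings (β, β′), while C3 and the exocyclic =CH carry the 4-oxyaryl rings (α, α′). One head-to-head stilbene photodimer holds all four carbons; only the β–β′ bond and the configuration of the ring-A carbon (C2) are kept.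
3. Cyclobutane 20 ⇐ intramolecular [2+2] photocycloaddition of bis-stilbene 19, whose resorcinol oxygens are joined by an unsymmetrical 3-oxybutanoyl bridge (aryl ester on the anisyl stilbene, sec-alkyl ether on the dihydrobenzofuranyl stilbene).
4. 19 ⇐ esterification of stilbene phenol 3 (HWE) with acid 18; 18 ⇐ Heck reaction of styrene 6 with bromodihydrobenzofuran 16; 16 ⇐ Rh-carbene C–H insertion, then C2 epimerisation.
5. Ring order: dihydrobenzofuran (step 8); cyclobutane inside a 13-membered bridge ring (step 13); bridge ring opened (step 14); cyclobutane opened and indane five-membered ring closed (step 16).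

Key step: step 13

Abbreviations: ring A = resorcinol ring of the anisyl stilbene; ring B = resorcinol ring of the second stilbene; DBF = (2R,3R)-3-(3,5-dimethoxyphenyl)-2-(4-methoxyphenyl)-2,3-dihydro-1-benzofuran-5-yl.

Assumption 1: the enantiomer of 4 is chosen so that the bridge stereocentre selects between the two mirror-related stackings in step 13 in favour of 20; both enantiomers of ethyl 3-hydroxybutanoate are equally available, and a trial irradiation would show the sense.

Assumption 2: Rh2(R-PTAD)4 is taken as the catalyst antipode that gives the (3R) series in step 8; if the sense is opposite, the S catalyst is used.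

**Step 1**
Reactants: 1 3-hydroxy-5-methoxybenzaldehyde; 2 diethyl (4-methoxybenzyl)phosphonate
Product: 3 3-methoxy-5-[(E)-2-(4-methoxyphenyl)ethenyl]phenol
Conditions: KOtBu (2.5 equiv), THF/DMF, 0 °C → rt; 1 M HCl work-up
Reagents that add atoms: none
Why: Horner–Wadsworth–Emmons reaction of the semistabilised benzylphosphonate anion with the aldehyde should give the E-stilbene, the extra base holding the phenol as a meta-phenoxide that does not deactivate the aldehyde.

**Step 2**
Reactants: 1 3-hydroxy-5-methoxybenzaldehyde; 4 ethyl 3-hydroxybutanoate (the enantiomer that delivers 20 in step 13)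
Product: 5 ethyl 3-(3-formyl-5-methoxyphenoxy)butanoate
Conditions: PPh3, DIAD, THF, 0 °C → rt
Reagents that add atoms: none
Why: Mitsunobu reaction in which the acidic formyl-phenol displaces the activated secondary alcohol with inversion, so the carbinol becomes the aryl ether of opposite configuration.

**Step 3**
Reactants: 5 ethyl 3-(3-formyl-5-methoxyphenoxy)butanoate
Product: 6 ethyl 3-(3-ethenyl-5-methoxyphenoxy)butanoate
Conditions: Ph3PCH3Br (1.2 equiv), NaHMDS (1.1 equiv), THF, 0 °C
Reagents that add atoms: methyltriphenylphosphonium bromide, C[P+](c1ccccc1)(c1ccccc1)c1ccccc1.[Br-]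
Why: Wittig methylenation of the aldehyde by the non-stabilised ylide should be much faster than attack on the ester, and the stereocentre (β to the ester) is not acidic.

**Step 4**
Reactants: 7 5-bromo-2-hydroxybenzaldehyde; 8 4-methoxybenzyl chloride
Product: 9 5-bromo-2-[(4-methoxyphenyl)methoxy]benzaldehyde
Conditions: K2CO3, DMF, 60 °C
Reagents that add atoms: none
Why: Williamson ether synthesis on the phenoxide installs the benzylic CH2 and aryl group that later become C2 and its 4-methoxyphenyl substituent.

**Step 5**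
Reactants: 9 5-bromo-2-[(4-methoxyphenyl)methoxy]benzaldehyde; 10 (3,5-dimethoxyphenyl)magnesium chloride
Product: 11 rac-{5-bromo-2-[(4-methoxyphenyl)methoxy]phenyl}(3,5-dimethoxyphenyl)methanol
Conditions: THF, −78 → 0 °C; aq. NH4Cl
Reagents that add atoms: none
Why: Grignard 1,2-addition to the aldehyde at low temperature, where the aryl bromide does not exchange; the racemic carbinol centre is removed in step 6.

**Step 6**
Reactants: 11 rac-{5-bromo-2-[(4-methoxyphenyl)methoxy]phenyl}(3,5-dimethoxyphenyl)methanol
Product: 12 {5-bromo-2-[(4-methoxyphenyl)methoxy]phenyl}(3,5-dimethoxyphenyl)methanone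
Conditions: activated MnO2, CH2Cl2, rt
Reagents that add atoms: none
Why: MnO2 oxidation of a doubly benzylic alcohol to the benzophenone leaves the ethers and the bromide untouched.

**Step 7**
Reactants: 12 {5-bromo-2-[(4-methoxyphenyl)methoxy]phenyl}(3,5-dimethoxyphenyl)methanone
Product: 13 hydrazone of 12 (E/Z mixture)
Conditions: N2H4·H2O (10 equiv), AcOH (cat.), EtOH, 80 °C
Reagents that add atoms: hydrazine (used as the hydrate), NN
Why: Condensation of the diaryl ketone with excess hydrazine gives the free hydrazone, and both geometric isomers lead to the same diazo compound.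

**Step 8**
Reactants: 13 hydrazone of 12
Product: 15 (2S,3R)-5-bromo-3-(3,5-dimethoxyphenyl)-2-(4-methoxyphenyl)-2,3-dihydro-1-benzofuran (2,3-cis), via diaryldiazomethane 14 (not isolated)
Conditions: MnO2, CH2Cl2, 0 °C, filter; then Rh2(R-PTAD)4 (1 mol%), CH2Cl2, 0 °C → rt
Reagents that add atoms: none
Why: Hydrazone oxidation gives the diaryldiazomethane, and Rh(II)-catalysed intramolecular C–H insertion of the donor/donor carbene into the activated O–CH2–aryl bond (1,5-insertion) closes the five-membered ring; the chiral carboxylate ligands set C3 (R) and the insertion delivers the 2,3-cis isomer (C2 S).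

**Step 9**
Reactants: 15 (2S,3R)-5-bromo-3-(3,5-dimethoxyphenyl)-2-(4-methoxyphenyl)-2,3-dihydro-1-benzofuran
Product: 16 (2R,3R)-5-bromo-3-(3,5-dimethoxyphenyl)-2-(4-methoxyphenyl)-2,3-dihydro-1-benzofuran (2,3-trans)
Conditions: BF3·OEt2 (0.2 equiv), CH2Cl2, −20 → 0 °C
Reagents that add atoms: none
Why: Acid-catalysed epimerisation by reversible ionisation of the C2–O bond to the 4-methoxybenzylic cation and reclosure should give the more stable trans isomer (C2 now R) without touching C3.

**Step 10**
Reactants: 6 ethyl 3-(3-ethenyl-5-methoxyphenoxy)butanoate; 16 (2R,3R)-5-bromo-3-(3,5-dimethoxyphenyl)-2-(4-methoxyphenyl)-2,3-dihydro-1-benzofuran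
Product: 17 ethyl 3-{3-[(E)-2-(DBF)ethenyl]-5-methoxyphenoxy}butanoate
Conditions: Pd2(dba)3 (2.5 mol%), [HP(t-Bu)3]BF4 (10 mol%), Cy2NMe (1.5 equiv), dioxane, 80 °C
Reagents that add atoms: none
Why: Mizoroki–Heck reaction in which syn insertion of the terminal styrene at its unsubstituted carbon and syn β-hydride elimination give the E-stilbene, with no stereocentre involved.

**Step 11**
Reactants: 17 ethyl 3-{3-[(E)-2-(DBF)ethenyl]-5-methoxyphenoxy}butanoate
Product: 18 3-{3-[(E)-2-(DBF)ethenyl]-5-methoxyphenoxy}butanoic acid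
Conditions: LiOH·H2O (3 equiv), THF/MeOH/H2O, 0 °C → rt; 1 M HCl to pH 3–4
Reagents that add atoms: lithium hydroxide, [Li+].[OH-]
Why: Saponification, in which hydroxide attacks the ester carbonyl far faster than it enolises the ester, so the β-aryloxy group is not eliminated.

**Step 12**
Reactants: 18 3-{3-[(E)-2-(DBF)ethenyl]-5-methoxyphenoxy}butanoic acid; 3 3-methoxy-5-[(E)-2-(4-methoxyphenyl)ethenyl]phenol
Product: 19 3-methoxy-5-[(E)-2-(4-methoxyphenyl)ethenyl]phenyl 3-{3-[(E)-2-(DBF)ethenyl]-5-methoxyphenoxy}butanoate (tethered bis-stilbene)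
Conditions: DCC (1.2 equiv), DMAP (0.1 equiv), CH2Cl2, 0 °C → rt
Reagents that add atoms: none
Why: Steglich esterification joins the two stilbenes through the five-atom O–C(=O)–CH2–CH(CH3)–O bridge between their resorcinol oxygens under conditions that spare both alkenes and all stereocentres.

**Step 13**
Reactants: 19 tethered bis-stilbene
Product: 20 macrocyclic head-to-head tetraarylcyclobutane (C1 4-methoxyphenyl, C2 ring A, C3 ring B, C4 DBF; 1,2-trans, 2,3-cis, 3,4-trans, 1,4-cis)
Conditions: hν (350 nm, Pyrex), degassed benzene, 1 mM, 10–20 °C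
Reagents that add atoms: none
Why: Excitation of one stilbene should give an intramolecular excimer with the ground-state stilbene held face to face by the bridge, which collapses by suprafacial [2πs+2πs] addition; the closest known reaction type is the photodimerisation of stilbenes and cinnamates joined by short or chiral diol tethers. The four-membered ring closes by [2+2] inside a new 13-membered bridge ring, and the bridge between the two resorcinol rings allows only the head-to-head pairing (β to β′, α to α′). The relative configuration of the four new stereocentres follows from the E geometry of both alkenes (aryls trans across each former double bond) and from the parallel stacking (like aryls cis across the two new bonds). Which of the two mirror-related stackings reacts, and hence the configuration of the ring-A carbon that becomes C2, is to be set by the single bridge stereocentre. The bridge is unsymmetrical by design: in this dimer the two resorcinol rings are related by a local mirror plane, so a C2-symmetric diol bridge would fit both stackings equally and leave the choice to the remote 4-oxyaryl groups. The step needs cycloaddition to win over E/Z isomerisation and Z-stilbene electrocyclisation; E/Z isomerisation is reversible under the light while the cyclobutane no longer absorbs, oxygen is excluded, and high dilution suppresses intermolecular dimers.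

**Step 14**
Reactants: 20 macrocyclic head-to-head tetraarylcyclobutane
Product: 21 bridge-opened cyclobutane (ring A = 3-hydroxy-5-methoxyphenyl; ring B = 3-methoxy-5-[(4-methoxy-4-oxobutan-2-yl)oxy]phenyl)
Conditions: K2CO3 (0.3 equiv), MeOH/THF, 0 °C, 30 min
Reagents that add atoms: methanol, CO
Why: Methoxide transesterification of the aryl ester opens the 13-membered ring much faster than the alkyl ester can undergo β-elimination; the bridge is cut here because the indane closure needs ring B in the plane of the new ring, where a model puts the bridged oxygens about 5–6 Å apart, beyond the reach of the three-carbon bridge.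

**Step 15**
Reactants: 21 bridge-opened cyclobutane
Product: 22 carbonate-capped cyclobutane (ring A = 3-methoxy-5-[(methoxycarbonyl)oxy]phenyl)
Conditions: ClCO2Me (1.5 equiv), pyridine, CH2Cl2, 0 °C
Reagents that add atoms: methyl chloroformate, COC(=O)Cl
Why: O-acylation of the freed phenol gives an aryl carbonate, which makes ring A a far poorer Friedel–Crafts partner than the dialkoxy ring B and so fixes which ring closes in step 16.

**Step 16**
Reactants: 22 carbonate-capped cyclobutane
Product: 23 (2S,3S,1E)-1-[(DBF)methylidene]-4-methoxy-3-(4-methoxyphenyl)-2-{3-methoxy-5-[(methoxycarbonyl)oxy]phenyl}-6-[(4-methoxy-4-oxobutan-2-yl)oxy]-2,3-dihydro-1H-indene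
Conditions: tris(2,4-dibromophenyl)aminium hexachloroantimonate (2.2 equiv, portionwise), 2,6-di-tert-butylpyridine (3 equiv), CH2Cl2, −40 °C; aq. NaHCO3/Na2S2O3 quench
Reagents that add atoms: none
Why: Proposed new method: one-electron oxidation of an alkoxyaryl ring should give a radical cation in which the strained, doubly 4-alkoxybenzylic cyclobutane bond (anisyl carbon to DBF carbon) breaks to a 1,4-radical cation. The cationic anisyl carbon is then captured by ring B in a five-membered Friedel–Crafts closure; ring A could only form a four-membered ring with this centre and, as a carbonate, is a poor partner for the other one. The remaining benzylic radical is oxidised by the second equivalent, and the cation loses the adjacent ring proton to the hindered base, giving the exocyclic alkene. C2 is carried over unchanged from the cyclobutane, C3 is set trans to the C2 aryl group in the ring closure, and the E alkene is the isomer that avoids the peri C7–H. Closure at either ortho position of ring B leads to the same target; the one para to the side-chain ether is drawn. The closest known reaction types are the aminium-salt or photoredox cycloreversion of 1,2-diarylcyclobutanes through the same 1,4-radical cation, the arene capture seen when such radical cations give tetralins, and the acid-mediated indane closure of 8–8′-linked stilbene dimers.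

**Step 17**
Reactants: 23 benzylidene-indane
Product: 24 (2S,3S,1E)-1-{[(2R,3R)-3-(3,5-dihydroxyphenyl)-2-(4-hydroxyphenyl)-2,3-dihydro-1-benzofuran-5-yl]methylidene}-2-(3,5-dihydroxyphenyl)-3-(4-hydroxyphenyl)-2,3-dihydro-1H-indene-4,6-diol (CNP0184753.1)
Conditions: BBr3 (20 equiv), CH2Cl2, −78 °C → rt; H2O, 0 °C
Reagents that add atoms: none
Why: BBr3 ether cleavage removes the six methyl ethers, the secondary alkyl aryl ether and the methyl carbonate (O–CH3 cleavage, CO2 lost on work-up); the dihydrobenzofuran C2–O bond can ionise but should reclose to the stable trans isomer, and no stereocentre is changed.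

**Compound list**

1 | 3-hydroxy-5-methoxybenzaldehyde | COc1cc(O)cc(C=O)c1 | starting material
2 | diethyl (4-methoxybenzyl)phosphonate | CCOP(=O)(Cc1ccc(OC)cc1)OCC | starting material
3 | 3-methoxy-5-[(E)-2-(4-methoxyphenyl)ethenyl]phenol | COc1ccc(/C=C/c2cc(O)cc(OC)c2)cc1 | intermediate
4 | ethyl 3-hydroxybutanoate (one enantiomer; this stereocentre is drawn without its configuration here and in 5, 6, 17–23 and F8) | CCOC(=O)CC(C)O | starting material
5 | ethyl 3-(3-formyl-5-methoxyphenoxy)butanoate | CCOC(=O)CC(C)Oc1cc(OC)cc(C=O)c1 | intermediate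
6 | ethyl 3-(3-ethenyl-5-methoxyphenoxy)butanoate | CCOC(=O)CC(C)Oc1cc(OC)cc(C=C)c1 | intermediate
7 | 5-bromo-2-hydroxybenzaldehyde (5-bromosalicylaldehyde) | O=Cc1cc(Br)ccc1O | starting material
8 | 4-methoxybenzyl chloride | COc1ccc(CCl)cc1 | starting material
9 | 5-bromo-2-[(4-methoxyphenyl)methoxy]benzaldehyde | COc1ccc(COc2ccc(Br)cc2C=O)cc1 | intermediate
10 | (3,5-dimethoxyphenyl)magnesium chloride (THF solution) | COc1cc(OC)cc([Mg]Cl)c1 | starting material
11 | rac-{5-bromo-2-[(4-methoxyphenyl)methoxy]phenyl}(3,5-dimethoxyphenyl)methanol | COc1ccc(COc2ccc(Br)cc2C(O)c2cc(OC)cc(OC)c2)cc1 | intermediate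
12 | {5-bromo-2-[(4-methoxyphenyl)methoxy]phenyl}(3,5-dimethoxyphenyl)methanone | COc1ccc(COc2ccc(Br)cc2C(=O)c2cc(OC)cc(OC)c2)cc1 | intermediate
13 | hydrazone of 12 (E/Z mixture) | COc1ccc(COc2ccc(Br)cc2C(=NN)c2cc(OC)cc(OC)c2)cc1 | intermediate
14 | {5-bromo-2-[(4-methoxyphenyl)methoxy]phenyl}(3,5-dimethoxyphenyl)diazomethane | COc1ccc(COc2ccc(Br)cc2C(=[N+]=[N-])c2cc(OC)cc(OC)c2)cc1 | intermediate
15 | (2S,3R)-5-bromo-3-(3,5-dimethoxyphenyl)-2-(4-methoxyphenyl)-2,3-dihydro-1-benzofuran (cis) | Brc1ccc2c(c1)[C@@H](c1cc(OC)cc(OC)c1)[C@@H](c1ccc(OC)cc1)O2 | intermediate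
16 | (2R,3R)-5-bromo-3-(3,5-dimethoxyphenyl)-2-(4-methoxyphenyl)-2,3-dihydro-1-benzofuran (trans) | Brc1ccc2c(c1)[C@@H](c1cc(OC)cc(OC)c1)[C@H](c1ccc(OC)cc1)O2 | intermediate
17 | ethyl 3-{3-[(E)-2-(DBF)ethenyl]-5-methoxyphenoxy}butanoate | CCOC(=O)CC(C)Oc1cc(OC)cc(/C=C/c2ccc3c(c2)[C@@H](c2cc(OC)cc(OC)c2)[C@H](c2ccc(OC)cc2)O3)c1 | intermediate
18 | 3-{3-[(E)-2-(DBF)ethenyl]-5-methoxyphenoxy}butanoic acid | OC(=O)CC(C)Oc1cc(OC)cc(/C=C/c2ccc3c(c2)[C@@H](c2cc(OC)cc(OC)c2)[C@H](c2ccc(OC)cc2)O3)c1 | intermediate
19 | 3-methoxy-5-[(E)-2-(4-methoxyphenyl)ethenyl]phenyl 3-{3-[(E)-2-(DBF)ethenyl]-5-methoxyphenoxy}butanoate (tethered bis-stilbene) | COc1ccc(/C=C/c2cc(OC)cc(OC(=O)CC(C)Oc3cc(OC)cc(/C=C/c4ccc5c(c4)[C@@H](c4cc(OC)cc(OC)c4)[C@H](c4ccc(OC)cc4)O5)c3)c2)cc1 | intermediate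
20 | macrocyclic head-to-head cyclobutane: C1 4-methoxyphenyl, C2 ring A, C3 ring B, C4 DBF (1,2-trans, 2,3-cis, 3,4-trans, 1,4-cis); ring A oxygen acylated and ring B oxygen alkylated by the 3-oxybutanoyl bridge (13-membered ring); the ring-A carbon has the configuration that becomes C2 of the indane | COc1ccc([C@@H]2[C@@H](c3cc(OC)cc(OC(=O)CC(C)O6)c3)[C@@H](c3cc(OC)cc6c3)[C@@H]2c2ccc3c(c2)[C@@H](c2cc(OC)cc(OC)c2)[C@H](c2ccc(OC)cc2)O3)cc1 | intermediate
21 | same cyclobutane, bridge opened: ring A = 3-hydroxy-5-methoxyphenyl, ring B = 3-methoxy-5-[(4-methoxy-4-oxobutan-2-yl)oxy]phenyl | COc1ccc([C@@H]2[C@@H](c3cc(OC)cc(O)c3)[C@@H](c3cc(OC)cc(OC(C)CC(=O)OC)c3)[C@@H]2c2ccc3c(c2)[C@@H](c2cc(OC)cc(OC)c2)[C@H](c2ccc(OC)cc2)O3)cc1 | intermediate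
22 | same cyclobutane, ring A = 3-methoxy-5-[(methoxycarbonyl)oxy]phenyl | COc1ccc([C@@H]2[C@@H](c3cc(OC)cc(OC(=O)OC)c3)[C@@H](c3cc(OC)cc(OC(C)CC(=O)OC)c3)[C@@H]2c2ccc3c(c2)[C@@H](c2cc(OC)cc(OC)c2)[C@H](c2ccc(OC)cc2)O3)cc1 | intermediate
23 | (2S,3S,1E)-1-[(DBF)methylidene]-4-methoxy-3-(4-methoxyphenyl)-2-{3-methoxy-5-[(methoxycarbonyl)oxy]phenyl}-6-[(4-methoxy-4-oxobutan-2-yl)oxy]-2,3-dihydro-1H-indene | COc1ccc([C@H]2c3c(OC)cc(OC(C)CC(=O)OC)cc3/C(=C/c3ccc4c(c3)[C@@H](c3cc(OC)cc(OC)c3)[C@H](c3ccc(OC)cc3)O4)[C@@H]2c2cc(OC)cc(OC(=O)OC)c2)cc1 | intermediate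
24 | (2S,3S,1E)-1-{[(2R,3R)-3-(3,5-dihydroxyphenyl)-2-(4-hydroxyphenyl)-2,3-dihydro-1-benzofuran-5-yl]methylidene}-2-(3,5-dihydroxyphenyl)-3-(4-hydroxyphenyl)-2,3-dihydro-1H-indene-4,6-diol | Oc1ccc([C@H]2c3c(O)cc(O)cc3/C(=C/c3ccc4c(c3)[C@@H](c3cc(O)cc(O)c3)[C@H](c3ccc(O)cc3)O4)[C@@H]2c2cc(O)cc(O)c2)cc1 | target

**Step count**

Total: 17 steps. Longest linear sequence: 14 steps (steps 4–17, from 5-bromosalicylaldehyde).

**Steps most likely to fail**

1. Step 16 (Proposed new method). After the benzylic bond breaks, the 1,4-radical cation may lose the second ring bond as well (full cycloreversion to the two stilbenes) before ring B captures the cation. The electron-rich benzylidene product may also be oxidised further, and the dihydrobenzofuran may open at the radical-cation stage.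
Fallback, known chemistry only, setting out from 16 and returning at 24: bromine–lithium exchange on 16 (n-BuLi) and paraformaldehyde give the benzylic alcohol F1, and Lawesson's reagent converts it into the thiol F2. Separately, HWE reaction of commercial 2-bromo-3,5-dimethoxybenzaldehyde with diethyl (3,5-dimethoxybenzyl)phosphonate gives the bromostilbene F3; lithiation and addition to 4-methoxybenzaldehyde give the triaryl carbinol F4. Acid (TsOH, CH2Cl2) ionises F4; the cation cyclises onto the alkene to the 2,3-trans indane, and the indanyl cation is trapped at C1 by thiol F2 to give the sulfide F5. Oxidation (mCPBA) gives the sulfone F6, and a Ramberg–Bäcklund reaction (KOH, CCl4, t-BuOH) installs the exocyclic alkene to give the hexamethyl ether F7. BBr3 then gives 24. This indane is formed racemic, so F5 (or F7) would arise as two diastereomers that have to be separated; the absolute control of C2 is given up.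

2. Step 13 (key step). E/Z isomerisation and Z-stilbene electrocyclisation may drain the substrate, and the single bridge stereocentre may discriminate poorly between the two stackings.
Fallback, setting out from the step-13 mixture and returning at 19: the route then rests on separation and recycling instead of kinetic face selection. The diastereomer from the other stacking, F8, differs from 20 next to the bridge (the bridge ends are chemically different), so chromatographic separation should be possible. F8 is returned to 19 by photocycloreversion at 254 nm, or by a catalytic amount of the aminium salt of step 16, and is irradiated again.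

3. Step 8. The insertion may proceed with poor enantio- or diastereocontrol, the diazo compound may be lost to azine formation, and C3 may erode in the following acid epimerisation through elimination and re-addition.
Fallback, setting out from 7 and returning at 16: 7 with two equivalents of 10 gives the hydroxybenzhydrol F9. Its o-quinone methide, generated in situ, is captured by the ylide from (4-methoxybenzyl)dimethylsulfonium tetrafluoroborate (Cs2CO3, CH2Cl2) in a [4+1] annulation that gives the racemic trans-dihydrobenzofuran F10 directly, with no epimerisation step. Preparative chromatography on a chiral stationary phase then gives 16.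

**Further compounds**

F1 | step 16 | [(2R,3R)-3-(3,5-dimethoxyphenyl)-2-(4-methoxyphenyl)-2,3-dihydro-1-benzofuran-5-yl]methanol | OCc1ccc2c(c1)[C@@H](c1cc(OC)cc(OC)c1)[C@H](c1ccc(OC)cc1)O2
F2 | step 16 | [(2R,3R)-3-(3,5-dimethoxyphenyl)-2-(4-methoxyphenyl)-2,3-dihydro-1-benzofuran-5-yl]methanethiol | SCc1ccc2c(c1)[C@@H](c1cc(OC)cc(OC)c1)[C@H](c1ccc(OC)cc1)O2
F3 | step 16 | 2-bromo-1-[(E)-2-(3,5-dimethoxyphenyl)ethenyl]-3,5-dimethoxybenzene | COc1cc(OC)cc(/C=C/c2cc(OC)cc(OC)c2Br)c1
F4 | step 16 | rac-{2-[(E)-2-(3,5-dimethoxyphenyl)ethenyl]-4,6-dimethoxyphenyl}(4-methoxyphenyl)methanol | COc1ccc(C(O)c2c(OC)cc(OC)cc2/C=C/c2cc(OC)cc(OC)c2)cc1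
F5 | step 16 | (1S,2S,3S)-1-{[(DBF)methyl]sulfanyl}-2-(3,5-dimethoxyphenyl)-4,6-dimethoxy-3-(4-methoxyphenyl)-2,3-dihydro-1H-indene (desired diastereomer) | COc1ccc([C@H]2c3c(OC)cc(OC)cc3[C@@H](SCc3ccc4c(c3)[C@@H](c3cc(OC)cc(OC)c3)[C@H](c3ccc(OC)cc3)O4)[C@@H]2c2cc(OC)cc(OC)c2)cc1
F6 | step 16 | sulfone of F5 | COc1ccc([C@H]2c3c(OC)cc(OC)cc3[C@@H](S(=O)(=O)Cc3ccc4c(c3)[C@@H](c3cc(OC)cc(OC)c3)[C@H](c3ccc(OC)cc3)O4)[C@@H]2c2cc(OC)cc(OC)c2)cc1
F7 | step 16 | hexamethyl ether of 24: (2S,3S,1E)-1-[(DBF)methylidene]-2-(3,5-dimethoxyphenyl)-4,6-dimethoxy-3-(4-methoxyphenyl)-2,3-dihydro-1H-indene | COc1ccc([C@H]2c3c(OC)cc(OC)cc3/C(=C/c3ccc4c(c3)[C@@H](c3cc(OC)cc(OC)c3)[C@H](c3ccc(OC)cc3)O4)[C@@H]2c2cc(OC)cc(OC)c2)cc1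
F8 | step 13 | diastereomer of 20 from the other stacking (all four cyclobutane centres inverted, bridge and DBF unchanged) | COc1ccc([C@H]2[C@H](c3cc(OC)cc(OC(=O)CC(C)O6)c3)[C@H](c3cc(OC)cc6c3)[C@H]2c2ccc3c(c2)[C@@H](c2cc(OC)cc(OC)c2)[C@H](c2ccc(OC)cc2)O3)cc1
F9 | step 8 | rac-4-bromo-2-[(3,5-dimethoxyphenyl)(hydroxy)methyl]phenol | COc1cc(OC)cc(C(O)c2cc(Br)ccc2O)c1
F10 | step 8 | rac-(2R*,3R*)-5-bromo-3-(3,5-dimethoxyphenyl)-2-(4-methoxyphenyl)-2,3-dihydro-1-benzofuran (racemate, trans; one enantiomer drawn) | Brc1ccc2c(c1)[C@@H](c1cc(OC)cc(OC)c1)[C@H](c1ccc(OC)cc1)O2
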